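Ring C, the hydroxy-enone ring ArC–C(=O)–CH=C(OH)–C(=C), is a masked 1,3-diketone peri-fused to resorcinol ring B. It is cut between its ketone carbon and the ring B carbon that lies ortho to the phenol OH and para to the diaryl ether oxygen, the most nucleophilic arene position. The precursor holds rings A, B, D, the dimethoxyphenyl ring and the ten-membered ether ring and bears a carboxylic acid on the ring D alkene carbon. In one flask Meldrum's acid adds two carbons and heating releases an acylketene that acylates ring B, closing ring C last. Ring D arises by Dieckmann closure, the macrocycle by SNAr.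

Key step: step 12

Ring names: ring A is the 2-oxyphenyl ketone ring, ring B the central resorcinol ring, ring C the hydroxy-enone ring, ring D the dihydro ring with the two ring stereocentres, ring E the 2,6-dioxyphenyl ring. Locants C1 to C4 in the Why lines are the dihydronaphthalene positions of ring D in compounds 10 to 17 (C1 ester carbon, C2 oxygen- or aryl-bearing carbon, C3 side-chain CH, C4 CHMe).

Assumption: 2 and 7 are taken as catalogue reagents (each is otherwise one acylation step away), and the Tol-BINAP enantiomer that delivers methyl to the Re face of the β-carbon in step 5 is to be established on the first run.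

Step 1
Reactants: 1 3-fluoroanisole; 2 (E)-N-methoxy-N-methylbut-2-enamide
Product: 3 (E)-1-(2-fluoro-6-methoxyphenyl)but-2-en-1-one
Conditions: n-BuLi, THF, −78 °C; then 2, −78 to −20 °C; aq. NH4Cl
Reagents that add atoms: none
Why: Directed ortho-lithiation between F and OMe gives the aryllithium, which should add once to the Weinreb amide (stable chelate, Weinreb ketone synthesis) and release the E-enone on work-up; no stereocentre is formed.

Step 2
Reactants: 4 2-(3,5-dihydroxyphenyl)acetic acid
Product: 5 benzyl 2-[3,5-bis(benzyloxy)phenyl]acetate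
Conditions: BnBr (3.3 equiv), K2CO3, DMF, 60 °C
Reagents that add atoms: benzyl bromide, BrCc1ccccc1
Why: Williamson etherification and carboxylate alkylation should benzylate both phenols and the acid, while the benzylic CH2 is not acidic enough for carbonate.

Step 3
Reactants: 5 benzyl 2-[3,5-bis(benzyloxy)phenyl]acetate
Product: 6 benzyl 2-[3,5-bis(benzyloxy)-2-formylphenyl]acetate
Conditions: POCl3, DMF, 0 to 60 °C; then aq. NaOAc
Reagents that add atoms: N,N-dimethylformamide, CN(C)C=O; water, O
Why: Vilsmeier–Haack formylation should go to the position ortho to one benzyloxy group and para to the other (the two such positions are equivalent by symmetry), the site between the two ethers being more hindered.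

Step 4
Reactants: 6 benzyl 2-[3,5-bis(benzyloxy)-2-formylphenyl]acetate; 7 S-ethyl 2-(triphenyl-λ5-phosphanylidene)ethanethioate
Product: 8 benzyl 2-{3,5-bis(benzyloxy)-2-[(E)-3-(ethylsulfanyl)-3-oxoprop-1-en-1-yl]phenyl}acetate
Conditions: toluene, 90 °C
Reagents that add atoms: none
Why: Wittig olefination with a stabilised ylide should give the E-enethioate, and the arylacetate CH2 cannot reach the aldehyde.

Step 5
Reactants: 8 benzyl 2-{3,5-bis(benzyloxy)-2-[(E)-3-(ethylsulfanyl)-3-oxoprop-1-en-1-yl]phenyl}acetate
Product: 9 benzyl 2-{3,5-bis(benzyloxy)-2-[(2R)-4-(ethylsulfanyl)-4-oxobutan-2-yl]phenyl}acetate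
Conditions: MeMgBr, CuI (cat.), Tol-BINAP (cat., whichever enantiomer gives the drawn configuration), t-BuOMe, −70 °C; aq. NH4Cl
Reagents that add atoms: methylmagnesium bromide, C[Mg]Br
Why: Copper-catalysed asymmetric conjugate addition of the Grignard reagent to the β-aryl enethioate, in which the chiral bisphosphine–copper complex delivers methyl to the Re face of the β-carbon and so sets the (R) benzylic centre, the benzyl ester being inert at this temperature.

Step 6
Reactants: 9 benzyl 2-{3,5-bis(benzyloxy)-2-[(2R)-4-(ethylsulfanyl)-4-oxobutan-2-yl]phenyl}acetate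
Product: 10 benzyl (4R)-5,7-bis(benzyloxy)-2-hydroxy-4-methyl-3,4-dihydronaphthalene-1-carboxylate (enol form of the β-keto ester)
Conditions: LiN(SiMe3)2 (2.2 equiv), THF, −78 to 0 °C; aq. NH4Cl
Reagents that add atoms: none
Why: Dieckmann condensation in which the arylacetate enolate attacks the more electrophilic thioester (6-exo-trig) and the product is held as its doubly stabilised enolate, which should make this mode win over attack of the thioester enolate on the benzyl ester; the benzylic stereocentre is not enolisable.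

Step 7
Reactants: 10 benzyl (4R)-5,7-bis(benzyloxy)-2-hydroxy-4-methyl-3,4-dihydronaphthalene-1-carboxylate; 3 (E)-1-(2-fluoro-6-methoxyphenyl)but-2-en-1-one
Product: 13 benzyl (3R,4R)-5,7-bis(benzyloxy)-3-[(2S)-4-(2-fluoro-6-methoxyphenyl)-4-oxobutan-2-yl]-2-hydroxy-4-methyl-3,4-dihydronaphthalene-1-carboxylate, via bis-silyl dienol ether 11 (not isolated), via silylated adduct 12 (not isolated)
Conditions: LiN(i-Pr)2 (2.2 equiv), Me3SiCl (2.4 equiv), THF, −78 °C; then 3, Me3SiOTf (cat.), CH2Cl2, −78 °C; 1 M HCl, THF
Reagents that add atoms: none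
Why: Vinylogous Mukaiyama–Michael addition in which the terminal carbon (C3) of the 1,3-bis(silyloxy)diene attacks the silyl-activated enone anti to the pseudo-axial C4 methyl group (3,4-trans), and the open antiperiplanar transition state, in which the enone methyl turns away from C4, should give the anti adduct with the (2S) side-chain centre.

Step 8
Reactants: 13 benzyl (3R,4R)-5,7-bis(benzyloxy)-3-[(2S)-4-(2-fluoro-6-methoxyphenyl)-4-oxobutan-2-yl]-2-hydroxy-4-methyl-3,4-dihydronaphthalene-1-carboxylate
Product: 14 benzyl (3R,4R)-5,7-bis(benzyloxy)-3-[(2S)-4-(2-fluoro-6-methoxyphenyl)-4-oxobutan-2-yl]-4-methyl-2-{[(trifluoromethyl)sulfonyl]oxy}-3,4-dihydronaphthalene-1-carboxylate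
Conditions: Tf2O, i-Pr2NEt, CH2Cl2, −78 °C
Reagents that add atoms: trifluoromethanesulfonic anhydride, O=S(=O)(OS(=O)(=O)C(F)(F)F)C(F)(F)F
Why: Enol triflate formation, in which only the β-keto ester enol is acidic enough for the amine base, so O-sulfonylation should occur at C2–O without touching the aryl ketone or epimerising C3.

Step 9
Reactants: 14 the enol triflate of step 8; 15 (2,6-dimethoxyphenyl)boronic acid
Product: 16 benzyl (3R,4R)-5,7-bis(benzyloxy)-2-(2,6-dimethoxyphenyl)-3-[(2S)-4-(2-fluoro-6-methoxyphenyl)-4-oxobutan-2-yl]-4-methyl-3,4-dihydronaphthalene-1-carboxylate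
Conditions: Pd(OAc)2 (cat.), SPhos (cat.), K3PO4, toluene/H2O, 90 °C
Reagents that add atoms: none
Why: Suzuki–Miyaura coupling of the electron-poor vinyl triflate, with a ligand made for di-ortho-substituted partners and excess boronic acid to offset protodeboronation; the stereocentres are not involved.

Step 10
Reactants: 16 the coupling product of step 9
Product: 17 (3R,4R)-2-(2,6-dimethoxyphenyl)-3-[(2S)-4-(2-fluoro-6-methoxyphenyl)-4-oxobutan-2-yl]-5,7-dihydroxy-4-methyl-3,4-dihydronaphthalene-1-carboxylic acid
Conditions: H2 (1 atm), Pd/C, EtOAc/MeOH, rt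
Reagents that add atoms: none
Why: Hydrogenolysis should remove both benzyl ethers and the benzyl ester in one operation, while the tetrasubstituted aryl-flanked alkene, the aryl fluoride and the hindered aryl ketone are expected to survive.

Step 11
Reactants: 17 the seco acid of step 10
Product: 18 macrocyclic acid, in which the ring B oxygen peri to the CHMe carbon is bonded to ring A ortho to the ketone (ten-membered ring; ring D still carries CO2H at C1)
Conditions: Cs2CO3, DMF (high dilution), 80 °C; aq. HCl
Reagents that add atoms: none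
Why: Intramolecular SNAr in which the phenoxide next to the CHMe-bearing carbon displaces the fluoride ortho to the ketone, the other phenoxide cannot reach it, the carboxylate is a poor nucleophile and high dilution should suppress oligomers.

Step 12
Reactants: 18 macrocyclic acid
Product: 21 tri-O-methyl ether of the target (ring C closed), via acyl Meldrum's acid 19 (not isolated), via acylketene 20 (not isolated)
Conditions: Meldrum's acid (2 equiv), DCC, DMAP (1.5 equiv), CH2Cl2, 0 °C to rt; then toluene (high dilution), 110 °C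
Reagents that add atoms: Meldrum's acid (2,2-dimethyl-1,3-dioxane-4,6-dione), CC1(C)OC(=O)CC(=O)O1
Why: DCC and DMAP should C-acylate Meldrum's acid with acid 18 to give 19, which at 110 °C loses acetone and CO2 in a retro-[4+2] fragmentation to the α-oxoketene 20. The ketene carbon is then attacked by the ring B carbon ortho to the phenol OH and para to the ether oxygen in an intramolecular Friedel–Crafts-type acylation, and tautomerisation gives the hydroxy-enone. The closest known reaction type is the thermal cyclisation of arylacetyl Meldrum's acids through acylketenes to naphthalene-1,3-diols. Ring C closes by 6-exo-dig attack on the ketene carbon at the peri position of the dihydronaphthalene. No stereocentre is formed, and the three existing ones are not enolisable under these neutral conditions. Site selectivity rests on geometry, since only that arene carbon reaches the ketene through a six-membered transition state (the phenol oxygen would need an eight-membered ring and the ring E positions in reach carry methoxy groups), while Meldrum's acid in excess over DMAP keeps the phenol protonated during acylation and dilution should suppress ketene dimerisation.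

Step 13
Reactants: 21 tri-O-methyl ether of the target
Product: 22 CNP0225737.1 (target)
Conditions: BBr3, CH2Cl2, −78 to 0 °C; aq. NaHCO3
Reagents that add atoms: none
Why: Lewis acid ether cleavage should remove the three methyl ethers (the one ortho to the ketone first, by chelation), while the diaryl ether, the ketone and the vinylogous acid survive and no stereocentre is touched.

Compound list
1 | 3-fluoroanisole | COc1cccc(F)c1 | starting material
2 | (E)-N-methoxy-N-methylbut-2-enamide | C/C=C/C(=O)N(C)OC | starting material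
3 | (E)-1-(2-fluoro-6-methoxyphenyl)but-2-en-1-one | C/C=C/C(=O)c1c(F)cccc1OC | intermediate
4 | 2-(3,5-dihydroxyphenyl)acetic acid | OC(=O)Cc1cc(O)cc(O)c1 | starting material
5 | benzyl 2-[3,5-bis(benzyloxy)phenyl]acetate | O=C(Cc1cc(OCc2ccccc2)cc(OCc2ccccc2)c1)OCc1ccccc1 | intermediate
6 | benzyl 2-[3,5-bis(benzyloxy)-2-formylphenyl]acetate | O=Cc1c(CC(=O)OCc2ccccc2)cc(OCc2ccccc2)cc1OCc1ccccc1 | intermediate
7 | S-ethyl 2-(triphenyl-λ5-phosphanylidene)ethanethioate | CCSC(=O)C=P(c1ccccc1)(c1ccccc1)c1ccccc1 | starting material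
8 | benzyl 2-{3,5-bis(benzyloxy)-2-[(E)-3-(ethylsulfanyl)-3-oxoprop-1-en-1-yl]phenyl}acetate | CCSC(=O)/C=C/c1c(CC(=O)OCc2ccccc2)cc(OCc2ccccc2)cc1OCc1ccccc1 | intermediate
9 | benzyl 2-{3,5-bis(benzyloxy)-2-[(2R)-4-(ethylsulfanyl)-4-oxobutan-2-yl]phenyl}acetate | CCSC(=O)C[C@@H](C)c1c(CC(=O)OCc2ccccc2)cc(OCc2ccccc2)cc1OCc1ccccc1 | intermediate
10 | benzyl (4R)-5,7-bis(benzyloxy)-2-hydroxy-4-methyl-3,4-dihydronaphthalene-1-carboxylate | C[C@@H]1CC(O)=C(C(=O)OCc2ccccc2)c2cc(OCc3ccccc3)cc(OCc3ccccc3)c21 | intermediate
11 | {(4R)-5,7-bis(benzyloxy)-1-[benzyloxy(trimethylsilyloxy)methylidene]-4-methyl-1,4-dihydronaphthalen-2-yl}oxy(trimethyl)silane (bis-silyl dienol ether of 10) | C[C@@H]1C=C(O[Si](C)(C)C)C(=C(OCc2ccccc2)O[Si](C)(C)C)c2cc(OCc3ccccc3)cc(OCc3ccccc3)c21 | intermediate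
12 | benzyl (3R,4R)-5,7-bis(benzyloxy)-3-[(2S)-4-(2-fluoro-6-methoxyphenyl)-4-(trimethylsilyloxy)but-3-en-2-yl]-4-methyl-2-(trimethylsilyloxy)-3,4-dihydronaphthalene-1-carboxylate | C[C@@H](C=C(O[Si](C)(C)C)c1c(F)cccc1OC)[C@H]1C(O[Si](C)(C)C)=C(C(=O)OCc2ccccc2)c2cc(OCc3ccccc3)cc(OCc3ccccc3)c2[C@@H]1C | intermediate
13 | benzyl (3R,4R)-5,7-bis(benzyloxy)-3-[(2S)-4-(2-fluoro-6-methoxyphenyl)-4-oxobutan-2-yl]-2-hydroxy-4-methyl-3,4-dihydronaphthalene-1-carboxylate | C[C@@H](CC(=O)c1c(F)cccc1OC)[C@H]1C(O)=C(C(=O)OCc2ccccc2)c2cc(OCc3ccccc3)cc(OCc3ccccc3)c2[C@@H]1C | intermediate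
14 | benzyl (3R,4R)-5,7-bis(benzyloxy)-3-[(2S)-4-(2-fluoro-6-methoxyphenyl)-4-oxobutan-2-yl]-4-methyl-2-{[(trifluoromethyl)sulfonyl]oxy}-3,4-dihydronaphthalene-1-carboxylate | C[C@@H](CC(=O)c1c(F)cccc1OC)[C@H]1C(OS(=O)(=O)C(F)(F)F)=C(C(=O)OCc2ccccc2)c2cc(OCc3ccccc3)cc(OCc3ccccc3)c2[C@@H]1C | intermediate
15 | (2,6-dimethoxyphenyl)boronic acid | COc1cccc(OC)c1B(O)O | starting material
16 | benzyl (3R,4R)-5,7-bis(benzyloxy)-2-(2,6-dimethoxyphenyl)-3-[(2S)-4-(2-fluoro-6-methoxyphenyl)-4-oxobutan-2-yl]-4-methyl-3,4-dihydronaphthalene-1-carboxylate | C[C@@H](CC(=O)c1c(F)cccc1OC)[C@H]1C(c2c(OC)cccc2OC)=C(C(=O)OCc2ccccc2)c2cc(OCc3ccccc3)cc(OCc3ccccc3)c2[C@@H]1C | intermediate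
17 | (3R,4R)-2-(2,6-dimethoxyphenyl)-3-[(2S)-4-(2-fluoro-6-methoxyphenyl)-4-oxobutan-2-yl]-5,7-dihydroxy-4-methyl-3,4-dihydronaphthalene-1-carboxylic acid | C[C@@H](CC(=O)c1c(F)cccc1OC)[C@H]1C(c2c(OC)cccc2OC)=C(C(=O)O)c2cc(O)cc(O)c2[C@@H]1C | intermediate
18 | macrocyclic acid (ten-membered diaryl ether; ring A OMe, ring E two OMe, ring B OH, CO2H on the ring D alkene carbon; configuration as in the target) | C[C@H]1CC(=O)c2c(OC)cccc2Oc2cc(O)cc3c2[C@H](C)[C@@H]1C(c1c(OC)cccc1OC)=C3C(=O)O | intermediate
19 | acyl Meldrum's acid of 18 (enol form) | C[C@H]1CC(=O)c2c(OC)cccc2Oc2cc(O)cc3c2[C@H](C)[C@@H]1C(c1c(OC)cccc1OC)=C3C(O)=C1C(=O)OC(C)(C)OC1=O | intermediate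
20 | acylketene from 19 | C[C@H]1CC(=O)c2c(OC)cccc2Oc2cc(O)cc3c2[C@H](C)[C@@H]1C(c1c(OC)cccc1OC)=C3C(=O)C=C=O | intermediate
21 | tri-O-methyl ether of the target (ring A OMe, ring E two OMe) | C[C@H]1CC(=O)c2c(OC)cccc2Oc2cc(O)c3c4c2[C@H](C)[C@@H]1C(c1c(OC)cccc1OC)=C4C(O)=CC3=O | intermediate
22 | CNP0225737.1 | C[C@H]1CC(=O)c2c(O)cccc2Oc2cc(O)c3c4c2[C@H](C)[C@@H]1C(c1c(O)cccc1O)=C4C(O)=CC3=O | target

Total step count: 13. Longest linear sequence: 12 steps (steps 2 to 13; step 1 makes the enone that enters at step 7).

Steps most likely to fail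

Step 9. Protodeboronation of the di-ortho-methoxy boronic acid may outrun transmetalation at the crowded vinyl–palladium centre, so that the triflate is recovered or hydrolysed. The fallback reverses the polarity of the coupling and sets out from 14: borylation with B2pin2 (PdCl2(dppf), KOAc, dioxane, 80 °C) should give the vinyl boronate F1, which is coupled with commercial 2-iodo-1,3-dimethoxybenzene (Pd(OAc)2, SPhos, K3PO4, toluene/H2O) and comes back to the route at 16.

Step 7. The enone faces may be poorly discriminated in the open transition state, which would give a mixture of epimers at the side-chain carbon (the ring carbon should still form trans to the methyl group). The fallback puts that centre under catalyst control and sets out from 10, through diene 11. Addition of 11 to (E)-but-2-enal under iminium catalysis with (2R,5R)-5-benzyl-2-tert-butyl-3-methylimidazolidin-4-one trifluoroacetate (CH2Cl2/H2O, −40 °C), which leaves the Si face of the β-carbon open, should give the aldehyde F2. 2-Fluoro-6-methoxyphenyllithium (from 1 and n-BuLi, 2.2 equiv, −78 °C; the enol is masked as its lithium enolate) then adds to give the benzylic alcohol F3, and MnO2 oxidation comes back to the route at 13.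

Step 12. C-acylation of Meldrum's acid by the crowded acrylic acid may be slow, so that rearrangement of the activated acid, ester formation at the free phenol or dimerisation of the ketene take over. The fallback uses an isolable β-keto ester and a Brønsted acid closure and sets out from 18: activation with carbonyldiimidazole and reaction with Mg(O2CCH2CO2t-Bu)2 (THF, rt) should give the β-keto tert-butyl ester F4, and Eaton's reagent (P2O5 in MeSO3H, rt) then effects the intramolecular Friedel–Crafts acylation with loss of the tert-butyl group and comes back to the route at 21.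

Further compounds
F1 | step 9 | benzyl (3R,4R)-5,7-bis(benzyloxy)-3-[(2S)-4-(2-fluoro-6-methoxyphenyl)-4-oxobutan-2-yl]-4-methyl-2-(4,4,5,5-tetramethyl-1,3,2-dioxaborolan-2-yl)-3,4-dihydronaphthalene-1-carboxylate | C[C@@H](CC(=O)c1c(F)cccc1OC)[C@H]1C(B2OC(C)(C)C(C)(C)O2)=C(C(=O)OCc2ccccc2)c2cc(OCc3ccccc3)cc(OCc3ccccc3)c2[C@@H]1C
F2 | step 7 | benzyl (3R,4R)-5,7-bis(benzyloxy)-2-hydroxy-4-methyl-3-[(2S)-4-oxobutan-2-yl]-3,4-dihydronaphthalene-1-carboxylate | C[C@@H](CC=O)[C@H]1C(O)=C(C(=O)OCc2ccccc2)c2cc(OCc3ccccc3)cc(OCc3ccccc3)c2[C@@H]1C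
F3 | step 7 | benzyl (3R,4R)-5,7-bis(benzyloxy)-3-[(2S)-4-(2-fluoro-6-methoxyphenyl)-4-hydroxybutan-2-yl]-2-hydroxy-4-methyl-3,4-dihydronaphthalene-1-carboxylate (carbinol centre not controlled) | C[C@@H](CC(O)c1c(F)cccc1OC)[C@H]1C(O)=C(C(=O)OCc2ccccc2)c2cc(OCc3ccccc3)cc(OCc3ccccc3)c2[C@@H]1C
F4 | step 12 | β-keto tert-butyl ester of 18 (C(=O)CH2CO2t-Bu on the ring D alkene carbon) | C[C@H]1CC(=O)c2c(OC)cccc2Oc2cc(O)cc3c2[C@H](C)[C@@H]1C(c1c(OC)cccc1OC)=C3C(=O)CC(=O)OC(C)(C)C
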